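The earlier runs and the new flask come from a simulation for substances that don't exist; the scatter is artificial.

Whatever path it takes, each target made costs one starting material and one reagent, so the smaller charge (the limiting reagent) caps target in a closed flask. Dividing the reading at the last time by that cap gives what I call the attainment, and the cap as a share of the starting material charged is the ceiling.

| flask | starting material | reagent | time |
|---|---|---|---|
| south | 0.120 M | 0.300 M |  |
| north-east | 0.0480 M | 0.228 M |  |
| south-east | 0.360 M | 0.300 M |  |
| north | 0.870 M | 0.300 M | 91 min |

| run | time / min | [target] / M |
|---|---|---|
| south run | 13 | 0.0038 |
| south run | 26 | 0.0096 |
| south run | 39 | 0.0161 |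
| south run | 52 | 0.0222 |
| south run | 65 | 0.0264 |
| south run | 78 | 0.0291 |
| south run | 91 | 0.0311 |
| north-east run | 13 | 7 × 10⁻⁴ |
| north-east run | 26 | 0.0021 |
| north-east run | 39 | 0.0027 |
| north-east run | 52 | 0.0042 |
| north-east run | 65 | 0.0038 |
| north-east run | 78 | 0.0054 |
| north-east run | 91 | 0.0053 |
| south-east run | 13 | 0.0192 |
| south-east run | 26 | 0.0754 |
| south-east run | 39 | 0.1276 |
| south-east run | 52 | 0.1493 |
| south-east run | 65 | 0.1572 |
| south-east run | 78 | 0.1556 |
| south-east run | 91 | 0.1508 |

(scatter of a reading: 4 × 10⁻⁴ M)

- Overall: starting material + reagent -> target.
- Constant volume, constant temperature.
- "The second partner" is reagent.
- An order is taken over about fifteen percent of the charge, up and down.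

1. the exponent of [starting material] in the starting rate at the charge of the south run (at the point where two percent of the starting material have become target) (one fixed amount of target, the same in the runs compared)
2. the exponent of [reagent] in the starting rate at the charge of the south run (at the point where two percent of the starting material have become target)
3. target in the north run at 91 min, as a share of the starting material charged

Take the starting material charge first, with reagent held at 0.300 M. By hand, raising it beyond the reagent charge lowers the ceiling: the south run has the full charge as its ceiling, the south-east run has 83.3 %, and the north run has 34.5 %. What the readings add is that attainment at the last time is higher at the higher charge, going from 25.9 % in the south run to 50.3 % in the south-east run.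

Extending that rise along the logarithm of the charge, I expect attainment of 69.8 % in the north run, so target at 24.1 % of the starting material charged.

The exponent in starting material reads 1.47 from the first readings of these two runs. That is at equal time, though, and the south-east flask already holds more target, so I expect a lower value at equal target.

Now turn the reagent charge. By hand, less reagent slows the flask without moving the ceiling while starting material is the smaller charge. The north-east run, with 0.228 M, attains 11.0 %, but it differs from the south run in both charges, so I commit to no reagent exponent of my own.

The forecast gave 1.05 (range 0.8 to 1.5) for the exponent in starting material, 1.7 (range 1 to 2.2) for the exponent in reagent and 24 % (range 17 % to 31 %) for the north run, holding that “In north, reagent limits”.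

The simulation gives exponents of 1.0 in starting material and 0.94 in reagent, and 24.5 % in the north run.

    starting material → intermediate (0.01680 min⁻¹)
    intermediate + reagent → target (0.1392 M⁻¹ min⁻¹)
    intermediate → side product (0.2112 min⁻¹)
    target → decomposed product (0.004482 min⁻¹)
    starting material + reagent + target → 2 target (1.596 M⁻² min⁻¹)

The north run therefore attains 71.0 % of its ceiling of 34.5 %, against my 69.8 %. The conversion of starting material, reagent and target into 2 target raises that attainment: the north run without this step gives 8.48 % instead of 24.5 %. With the charges and so the ceiling unchanged in that run, its attainment falls to 24.6 %.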